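The data are simulated with constants of no real substance, noise included.

- These flasks are slow: zeta's free catalyst has made about 137 turnovers after 25.0 d, alpha's 382 after 8.00 d, so I ask how those turnovers divide.

| flask | left-handed substrate | right-handed substrate | reagent | free catalyst | racemization catalyst | temperature | remark | time |
|---|---|---|---|---|---|---|---|---|
| zeta | 45 mM | 45 mM | 21 mM | 0.13 mM | 0.22 mM | 65 °C | run made earlier |  |
| alpha | 45 mM | 45 mM | 78 mM | 0.13 mM | 0.22 mM | 85 °C | run made earlier |  |
| red | 45 mM | 45 mM | 99.0 mM | 0.13 mM | 0.22 mM | 100 °C |  | 5.0 d |
| green | 45 mM | 45 mM | 25.0 mM | 0.13 mM | 0.22 mM | 70 °C |  | 5.0 d |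

- zeta (time / d: left-handed product / %, right-handed product / %, left-handed substrate / %): 1.25: 2.5, 0.2, 49.4; 3.00: 1.9, 0.8, 45.7; 6.00: 3.4, 3.7, 47.7; 10.0: 5.0, 3.7, 44.3; 25.0: 12.9, 6.9, 42.0
- alpha (time / d: left-handed product / %, right-handed product / %, left-handed substrate / %): 0.500: 5.3, 2.6, 45.9; 1.04: 8.6, 5.2, 43.0; 2.00: 16.0, 11.9, 35.9; 4.00: 23.6, 14.9, 28.3; 8.00: 33.5, 21.7, 21.8

(readings scatter by 1 percentage point)

- free catalyst is single-handed; left-handed substrate and right-handed substrate are mirror images of each other, charged as a racemate, each of them at the stated concentration

- which of the two ends with the higher share of left-handed product in all that became left-handed product or right-handed product ("neither" if they lie within 2 percentage points) (red / green / neither)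
- share of left-handed product in all that became left-handed product or right-handed product, red
- share of left-handed product in all that became left-handed product or right-handed product, green

- In alpha at 8.00 d the products read 12 percentage points apart, but the substrates, right-handed taken from the balance, read 1.2 points apart, far less, so I take it that racemization catalyst keeps them level.
- While they stay level, I carry one reading: alpha's summed readings give 60.7 %, the left-handed share of turnovers, which corresponds to a selectivity factor of 1.54.
- Zeta's last reading gives 65.2 %, but on a product total of 19.8 % with a scatter of 1 point per reading, so I read no temperature trend.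
- To whoever takes over: expect green near zeta's 7.10 % of product at 6.00 d and red well beyond alpha's 38.5 % at 4.00 d, both near 60.7 %, so my answer is neither.
- Don't change reagent on the strength of these runs: zeta and alpha differ in [reagent], 21 mM against 78 mM, and also in temperature, 65 °C against 85 °C, so they can't separate the two settings.
- The forecast says 59.3 % for red, 63 % for green, and green, unlike my reckoning, because “Selectivity should fall with temperature”.
- Red gives 60.4 % and green 60.1 %, so the answer is neither. In red at 5.00 d, racemization catalyst stands at 2.73 % of its charge, with left-handed substrate at 10.9 % against right-handed at 15.6 %. Green's products total 8.64 %, and 60.7 % of that is 5.24 % of left-handed product, where green holds 5.19 %.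

    reagent + free catalyst + left-handed substrate → free catalyst + left-handed product (k = 2100 L² mol⁻² h⁻¹, Ea = 65.0 kJ mol⁻¹)
    reagent + free catalyst + right-handed substrate → free catalyst + right-handed product (k = 1200 L² mol⁻² h⁻¹, Ea = 60.0 kJ mol⁻¹)
    left-handed substrate + racemization catalyst ⇌ right-handed substrate + racemization catalyst, rate k3*[racemization catalyst]*[left-handed substrate] forward; the back reaction follows from the equilibrium constant (k = 220 L mol⁻¹ h⁻¹, Ea = 62.0 kJ mol⁻¹)
    racemization catalyst → spent catalyst (k = 0.0300 h⁻¹, Ea = 128 kJ mol⁻¹)
    (constants at 100 °C)

- Take the neighbour of green with 15 mM of reagent: the share again sends 60.7 % of its turnovers left. The computed flask gives 60.2 %, with 3.17 % of left-handed product and 2.10 % of right-handed.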